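**Retrosynthetic overview**
1. Target 17 ← hydrogenolysis of the benzylated depside 16 ← O4'-benzylation and O2'-methylation of resorcylate 14 ← dehydrogenation of cyclohexane-2,4-dione 13.
2. Feature used: ring B is a resorcylate in which C1' (carboxyl) and C2' (oxygen) map onto a malonate, C3' (acyloxy), C4' (oxygen) and C5' onto an alpha-acyloxy ketone, and C6' (propyl) onto butanal. Dione 13 is therefore cut at C1'–C6' and C2'–C3' into dibenzyl malonate 11 and the alpha'-aroyloxy enone 10.
3. Enone 10 ← Wittig reaction of butanal 9 with acyloxy ylide 8 ← ring A acid 5 + chloro ylide 6; 5 ← 5-propylresorcinol 1 by formylation, benzylation and Pinnick oxidation.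
4. Ring order: ring A is carried through from 1; ring B is the only ring formed (step 6, as a saturated dione) and is aromatized in step 7.

Key step: step 6

Remark: the target has no stereocentre; ylide 6 is taken as a purchasable reagent (the stabilized ylide derived from 1,3-dichloroacetone and PPh3), and 13 is drawn as its triketo form although it should exist as enol tautomers.

Step 1
Reactants: 1 5-propylresorcinol
Product: 3 2,4-dihydroxy-6-propylbenzaldehyde, via aryl iminium chloride 2 (not isolated)
Conditions: POCl3, DMF, MeCN, 0 °C to rt; then H2O, 50 °C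
Reagents that add atoms: N,N-dimethylformamide CN(C)C=O; water O
Why: Vilsmeier–Haack formylation of a 5-alkylresorcinol should go at the position ortho to one hydroxyl and para to the other (next to the propyl group) rather than between the two hydroxyls, and aqueous work-up hydrolyses iminium salt 2 to the aldehyde.

Step 2
Reactants: 3 2,4-dihydroxy-6-propylbenzaldehyde
Product: 4 2,4-bis(benzyloxy)-6-propylbenzaldehyde
Conditions: BnBr (2.4 equiv), K2CO3, DMF, 60 °C
Reagents that add atoms: benzyl bromide BrCc1ccccc1
Why: Williamson ether synthesis in warm DMF should alkylate both phenols, including the one hydrogen-bonded to the aldehyde.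

Step 3
Reactants: 4 2,4-bis(benzyloxy)-6-propylbenzaldehyde
Product: 5 2,4-bis(benzyloxy)-6-propylbenzoic acid
Conditions: NaClO2, NaH2PO4, 2-methyl-2-butene, t-BuOH–THF–H2O, rt
Reagents that add atoms: sodium chlorite [Na+].[O-]Cl=O
Why: Pinnick oxidation converts the hindered, electron-rich aldehyde into the acid without touching the benzyl ethers, the alkene scavenger removing hypochlorous acid before it can chlorinate the ring.

Step 4
Reactants: 5 2,4-bis(benzyloxy)-6-propylbenzoic acid; 6 1-chloro-3-(triphenylphosphoranylidene)propan-2-one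
Product: 8 2-oxo-3-(triphenylphosphoranylidene)propyl 2,4-bis(benzyloxy)-6-propylbenzoate, via cesium carboxylate 7 (not isolated)
Conditions: Cs2CO3 (1.0 equiv), DMF, rt; then 6, NaI (cat.), 60 °C
Reagents that add atoms: none
Why: SN2 displacement of the alpha-chloro ketone chloride by the cesium carboxylate under iodide (Finkelstein) catalysis should work because the attacking oxygen lies outside the hindered carbonyl pocket and the acyl-stabilized ylide is too weakly basic to interfere.

Step 5
Reactants: 8 2-oxo-3-(triphenylphosphoranylidene)propyl 2,4-bis(benzyloxy)-6-propylbenzoate; 9 butanal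
Product: 10 (E)-2-oxohept-3-en-1-yl 2,4-bis(benzyloxy)-6-propylbenzoate
Conditions: butanal (3 equiv), toluene, 80 °C, sealed vessel
Reagents that add atoms: none
Why: Wittig olefination with a ketone-stabilized ylide should give the (E)-enone selectively and needs no added base, so neither butanal nor the alpha-acyloxy ketone is enolized.

Step 6
Reactants: 10 (E)-2-oxohept-3-en-1-yl 2,4-bis(benzyloxy)-6-propylbenzoate; 11 dibenzyl malonate
Product: 13 benzyl 3-{[2,4-bis(benzyloxy)-6-propylbenzoyl]oxy}-2,4-dioxo-6-propylcyclohexane-1-carboxylate (racemic diastereomer/enol mixture), via acyclic Michael adduct 12 (not isolated)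
Conditions: 11, KOtBu (1.1 equiv), THF, 0 °C; add 10, 0 °C to reflux; then 1 M HCl, 0 °C
Reagents that add atoms: none
Why: Proposed new method: the potassium malonate of 11 adds to C4 of the heptenone unit of 10 (the beta carbon, which carries the propyl group) to give 12, proton transfer then forms the ketone enolate on the acyloxy-bearing C1, and this enolate attacks one malonate ester carbonyl and expels benzyl oxide, so that C1'–C6' and then C2'–C3' are made. The closest known reaction is the malonate–enone Michael addition/Dieckmann-type Claisen cyclization that gives 6-alkylcyclohexane-2,4-dione-1-carboxylates, which tolerates an alkyl group on the alpha' carbon but has not been run with an acyloxy group there. Ring B closes in a 6-exo-trig (enolexo) mode at the ester carbonyl. The stereocentres formed at C1', C3' and C6' are not controlled, because all three are removed by enolization and by the aromatization of step 7. The step needs conjugate rather than carbonyl addition (soft, stabilized malonate anion), closure from the alpha' carbon (closure from the other alpha carbon would give a four-membered ring) and an intact depside ester; the last is secured by the two ortho substituents of the ring A benzoate (benzyloxy and propyl), which block benzyl oxide attack, enolate acyl transfer and furanone-forming attack of the C5' enolate on the aroyl carbonyl. Deprotonation of the product to its vinylogous carboxylate anion draws the equilibria forward.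

Step 7
Reactants: 13 benzyl 3-{[2,4-bis(benzyloxy)-6-propylbenzoyl]oxy}-2,4-dioxo-6-propylcyclohexane-1-carboxylate
Product: 14 benzyl 3-{[2,4-bis(benzyloxy)-6-propylbenzoyl]oxy}-2,4-dihydroxy-6-propylbenzoate
Conditions: DDQ (1.15 equiv), 1,4-dioxane, 80 °C
Reagents that add atoms: none
Why: Quinone dehydrogenation should work because DDQ abstracts hydride from C6'–H of the enol tautomers (allylic to the C1'=C2' or C4'=C5' enol) and proton loss with tautomerization gives the resorcylate, a path that does not involve the blocked C3' and that phenol benzyl ethers tolerate.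

Step 8
Reactants: 14 benzyl 3-{[2,4-bis(benzyloxy)-6-propylbenzoyl]oxy}-2,4-dihydroxy-6-propylbenzoate
Product: 15 benzyl 4-(benzyloxy)-3-{[2,4-bis(benzyloxy)-6-propylbenzoyl]oxy}-2-hydroxy-6-propylbenzoate
Conditions: BnBr (1.05 equiv), K2CO3 (1.05 equiv), acetone, rt
Reagents that add atoms: benzyl bromide BrCc1ccccc1
Why: Williamson etherification should go to O4', the more acidic, non-chelated phenol, because the C2' hydroxyl is hydrogen-bonded to the benzyl ester carbonyl and flanked on both sides.

Step 9
Reactants: 15 benzyl 4-(benzyloxy)-3-{[2,4-bis(benzyloxy)-6-propylbenzoyl]oxy}-2-hydroxy-6-propylbenzoate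
Product: 16 benzyl 4-(benzyloxy)-3-{[2,4-bis(benzyloxy)-6-propylbenzoyl]oxy}-2-methoxy-6-propylbenzoate
Conditions: MeI (5 equiv), K2CO3, DMF, rt
Reagents that add atoms: iodomethane CI
Why: Williamson methylation of the remaining chelated phenol with the small electrophile iodomethane in DMF should proceed, the doubly ortho-substituted aroyl ester resisting migration to the neighbouring phenoxide.

Step 10
Reactants: 16 benzyl 4-(benzyloxy)-3-{[2,4-bis(benzyloxy)-6-propylbenzoyl]oxy}-2-methoxy-6-propylbenzoate
Product: 17 3-[(2,4-dihydroxy-6-propylbenzoyl)oxy]-4-hydroxy-2-methoxy-6-propylbenzoic acid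
Conditions: H2 (1 atm), Pd/C (10%), EtOAc, rt
Reagents that add atoms: none
Why: Catalytic hydrogenolysis should cleave the three benzyl ethers and the benzyl ester in one neutral operation while leaving the aryl ester (depside) bond and the methyl ether intact.

**Compound list**
1 | 5-propylresorcinol (5-propylbenzene-1,3-diol) | CCCc1cc(O)cc(O)c1 | starting material
2 | N-[(2,4-dihydroxy-6-propylphenyl)methylidene]-N-methylmethanaminium chloride (not isolated) | CCCc1cc(O)cc(O)c1C=[N+](C)C.[Cl-] | intermediate
3 | 2,4-dihydroxy-6-propylbenzaldehyde | CCCc1cc(O)cc(O)c1C=O | intermediate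
4 | 2,4-bis(benzyloxy)-6-propylbenzaldehyde | CCCc1cc(OCc2ccccc2)cc(OCc2ccccc2)c1C=O | intermediate
5 | 2,4-bis(benzyloxy)-6-propylbenzoic acid | CCCc1cc(OCc2ccccc2)cc(OCc2ccccc2)c1C(=O)O | intermediate
6 | 1-chloro-3-(triphenylphosphoranylidene)propan-2-one | ClCC(=O)C=P(c1ccccc1)(c1ccccc1)c1ccccc1 | starting material
7 | cesium 2,4-bis(benzyloxy)-6-propylbenzoate (not isolated) | CCCc1cc(OCc2ccccc2)cc(OCc2ccccc2)c1C(=O)[O-].[Cs+] | intermediate
8 | 2-oxo-3-(triphenylphosphoranylidene)propyl 2,4-bis(benzyloxy)-6-propylbenzoate | CCCc1cc(OCc2ccccc2)cc(OCc2ccccc2)c1C(=O)OCC(=O)C=P(c1ccccc1)(c1ccccc1)c1ccccc1 | intermediate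
9 | butanal | CCCC=O | starting material
10 | (E)-2-oxohept-3-en-1-yl 2,4-bis(benzyloxy)-6-propylbenzoate | CCC/C=C/C(=O)COC(=O)c1c(CCC)cc(OCc2ccccc2)cc1OCc1ccccc1 | intermediate
11 | dibenzyl malonate | O=C(CC(=O)OCc1ccccc1)OCc1ccccc1 | starting material
12 | dibenzyl 2-{1-[(2,4-bis(benzyloxy)-6-propylbenzoyl)oxy]-2-oxoheptan-4-yl}propanedioate (racemic, not isolated) | CCCC(CC(=O)COC(=O)c1c(CCC)cc(OCc2ccccc2)cc1OCc1ccccc1)C(C(=O)OCc1ccccc1)C(=O)OCc1ccccc1 | intermediate
13 | benzyl 3-{[2,4-bis(benzyloxy)-6-propylbenzoyl]oxy}-2,4-dioxo-6-propylcyclohexane-1-carboxylate (racemic mixture of diastereomers and enol tautomers) | CCCC1CC(=O)C(OC(=O)c2c(CCC)cc(OCc3ccccc3)cc2OCc2ccccc2)C(=O)C1C(=O)OCc1ccccc1 | intermediate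
14 | benzyl 3-{[2,4-bis(benzyloxy)-6-propylbenzoyl]oxy}-2,4-dihydroxy-6-propylbenzoate | CCCc1cc(O)c(OC(=O)c2c(CCC)cc(OCc3ccccc3)cc2OCc2ccccc2)c(O)c1C(=O)OCc1ccccc1 | intermediate
15 | benzyl 4-(benzyloxy)-3-{[2,4-bis(benzyloxy)-6-propylbenzoyl]oxy}-2-hydroxy-6-propylbenzoate | CCCc1cc(OCc2ccccc2)c(OC(=O)c2c(CCC)cc(OCc3ccccc3)cc2OCc2ccccc2)c(O)c1C(=O)OCc1ccccc1 | intermediate
16 | benzyl 4-(benzyloxy)-3-{[2,4-bis(benzyloxy)-6-propylbenzoyl]oxy}-2-methoxy-6-propylbenzoate | CCCc1cc(OCc2ccccc2)c(OC(=O)c2c(CCC)cc(OCc3ccccc3)cc2OCc2ccccc2)c(OC)c1C(=O)OCc1ccccc1 | intermediate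
17 | 3-[(2,4-dihydroxy-6-propylbenzoyl)oxy]-4-hydroxy-2-methoxy-6-propylbenzoic acid | CCCc1cc(O)cc(O)c1C(=O)Oc1c(O)cc(CCC)c(C(=O)O)c1OC | target

**Total step count:** 10 steps.
**Longest linear sequence:** 10 steps (1 → 17); compounds 6, 9 and 11 enter as purchased reagents.

**Steps most likely to fail**

Step 6. The alpha-acyloxy ketone may be consumed by enolate-mediated acyl transfer or alkoxide cleavage before the slow Claisen closure, or the adduct may stall as its unreactive malonate anion. The fallback uses known chemistry, sets out from 11 and 5 and comes back at 13. Dibenzyl malonate 11 is condensed with purchased (E)-hept-3-en-2-one (CCC/C=C/C(C)=O) under the classical conditions (KOtBu, THF, reflux). This passes through the acyclic adduct dibenzyl 2-(2-oxoheptan-4-yl)propanedioate F1 and should give benzyl 2,4-dioxo-6-propylcyclohexane-1-carboxylate F2. Regitz diazo transfer (4-acetamidobenzenesulfonyl azide, Et3N, MeCN, 0 °C) at C3, the carbon between the two ketones, should give benzyl 3-diazo-2,4-dioxo-6-propylcyclohexane-1-carboxylate F3. Rh2(OAc)4-catalysed O–H insertion of the derived carbenoid into ring A acid 5 (CH2Cl2, rt) places the aroyloxy group and a hydrogen on C3' and delivers 13. Steps 1–3 still supply 5; steps 4 and 5 are no longer needed.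

Step 7. Hydride abstraction from the strongly enolized, acceptor-substituted dione may be slow or incomplete, and prolonged heating may bring oxidation at benzylic positions. The fallback runs from 13 back to 14 by halogenation and dehydrohalogenation in place of hydride abstraction. Br2 (1 equiv) in DMF at 0 °C should brominate the enol carbon to give benzyl 3-{[2,4-bis(benzyloxy)-6-propylbenzoyl]oxy}-3-bromo-2,4-dioxo-6-propylcyclohexane-1-carboxylate F4. Warming the same solution to about 80 °C should then remove HBr, through enolization and bromine transfer mediated by the HBr–DMF formed, and give 14, as in the bromine/DMF aromatization of 3-substituted dihydroresorcylates.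

Step 9. The chelated, doubly flanked O2' phenoxide may alkylate slowly, which gives the neighbouring aroyl group time to migrate from O3' to O2' and the benzyl ester time to be cleaved. The fallback runs from 15 to 16 by Mitsunobu etherification (MeOH, PPh3, DIAD, THF, 0 °C to rt). This is a redox condensation instead of a carbonate-mediated SN2 reaction: the phenol is deprotonated only within an ion pair and is methylated by the methoxyphosphonium ion. It makes no new compound (F0).

**Further compounds**
F1 | step 6 | dibenzyl 2-(2-oxoheptan-4-yl)propanedioate (racemic, not isolated) | CCCC(CC(C)=O)C(C(=O)OCc1ccccc1)C(=O)OCc1ccccc1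
F2 | step 6 | benzyl 2,4-dioxo-6-propylcyclohexane-1-carboxylate (racemic, enol tautomers) | CCCC1CC(=O)CC(=O)C1C(=O)OCc1ccccc1
F3 | step 6 | benzyl 3-diazo-2,4-dioxo-6-propylcyclohexane-1-carboxylate (racemic) | CCCC1CC(=O)C(=[N+]=[N-])C(=O)C1C(=O)OCc1ccccc1
F4 | step 7 | benzyl 3-{[2,4-bis(benzyloxy)-6-propylbenzoyl]oxy}-3-bromo-2,4-dioxo-6-propylcyclohexane-1-carboxylate (mixture of diastereomers) | CCCC1CC(=O)C(Br)(OC(=O)c2c(CCC)cc(OCc3ccccc3)cc2OCc2ccccc2)C(=O)C1C(=O)OCc1ccccc1
F0 | step 9 | none | none
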